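**Retrosynthetic overview**
- The angelate is put on last, onto the free C1 ring alcohol; both acetates are already in place.
- The only ring is closed once, C1→C6, from an acyclic (2Z,6E)-farnesane acetal, as the farnesyl C1 cation closes onto the C6=C7 olefin.
- The resulting C7 cation is quenched by a hydride relayed from the C1 side (here from the O-benzyl group on the C1 oxygen), so C1, C6 and C7 are set in one operation.
- The acyclic precursor comes from a C3–C4 union of a Z-alkenylzinc (C1–C3, carrying the dibenzyl acetal) with a C4–C13 hydroxy aldehyde.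
- The aldehyde comes from prenal by propargylation, carboalumination and oxirane homologation; the alkenyl piece comes from but-2-yn-1-ol.

Assumption: atoms carry farnesane/bisabolane numbers (ring C1–C6, C15 methyl on C3, side chain C7–C13 on C6, C14 methyl on C7); the target is then (1S,4R,6S,7R,9R), with C1–O and C4–O cis to each other and trans to the side chain.

**Step 1**
Reactants: 1 3-methylbut-2-enal (prenal); 2 4,4,5,5-tetramethyl-2-(propa-1,2-dien-1-yl)-1,3,2-dioxaborolane
Product: 3 (R)-6-methylhept-5-en-1-yn-4-ol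
Conditions: (R)-TRIP (5 mol%), 4 Å MS, toluene, −20 °C
Reagents that add atoms: none
Why: Chiral phosphoric acid-catalysed allenylboronate propargylation (SE2′, closed six-membered transition state) in which (R)-TRIP is expected to direct the CH2 terminus to the Re face of prenal and so give the R carbinol (C9 of the target); the other catalyst hand is used if the sense proves reversed.

**Step 2**
Reactants: 3 (R)-6-methylhept-5-en-1-yn-4-ol
Product: 6 (3E,6R)-4,8-dimethylnona-3,7-diene-1,6-diol, via alkenyldimethylalane 4 (not isolated), via lithium alkenylalanate 5 (not isolated)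
Conditions: Me3Al (3.5 equiv), Cp2ZrCl2 (0.25 equiv), CH2Cl2, 0 °C → rt; evaporate; n-BuLi, THF/hexane, −78 °C; oxirane, −78 → 0 °C; aq. Rochelle salt
Reagents that add atoms: trimethylaluminium C[Al](C)C; oxirane C1CO1
Why: Negishi carboalumination adds CH3 and Al syn across the terminal alkyne (CH3 to the internal carbon) and the derived alanate opens oxirane with retention, which fixes the E trisubstituted olefin (C6=C7 of the target) while the free hydroxyl rides along as its aluminium alkoxide.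

**Step 3**
Reactants: 6 (3E,6R)-4,8-dimethylnona-3,7-diene-1,6-diol
Product: 7 (3E,6R)-6-hydroxy-4,8-dimethylnona-3,7-dienal
Conditions: TEMPO (10 mol%), PhI(OAc)2 (1.1 equiv), CH2Cl2, 0 °C → rt; used at once
Reagents that add atoms: none
Why: Oxoammonium (TEMPO) oxidation takes the unhindered primary alcohol in preference to the hindered secondary allylic one and is mild enough to leave the skipped olefin unconjugated; no stereocentre is touched.

**Step 4**
Reactants: 8 but-2-yn-1-ol
Product: 10 (Z)-3-iodobut-2-en-1-ol, via cyclic sodium alkenylalanate 9 (not isolated)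
Conditions: NaAlH2(OCH2CH2OMe)2, THF, 0 °C → rt; I2, −78 → 0 °C
Reagents that add atoms: iodine II
Why: Hydroxyl-directed trans-hydroalumination puts aluminium on C3 cis to the CH2O group in a five-membered alanate, and iodinolysis with retention gives the Z iodide.

**Step 5**
Reactants: 10 (Z)-3-iodobut-2-en-1-ol
Product: 11 (Z)-3-iodobut-2-enal
Conditions: MnO2, CH2Cl2, rt, dark; used crude
Reagents that add atoms: none
Why: Neutral allylic oxidation with MnO2 keeps the Z geometry.

**Step 6**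
Reactants: 11 (Z)-3-iodobut-2-enal
Product: 12 (Z)-1,1-bis(benzyloxy)-3-iodobut-2-ene
Conditions: BnOSiMe3 (2.2 equiv), TMSOTf (2 mol%), CH2Cl2, −78 °C; pyridine quench
Reagents that add atoms: benzyloxytrimethylsilane C[Si](C)(C)OCc1ccccc1
Why: Noyori acetalisation (alkoxysilane/TMSOTf) is aprotic and run at −78 °C, so neither Z/E isomerisation nor addition–elimination at the iodinated carbon intervenes.

**Step 7**
Reactants: 12 (Z)-1,1-bis(benzyloxy)-3-iodobut-2-ene; 7 (3E,6R)-6-hydroxy-4,8-dimethylnona-3,7-dienal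
Product: 16 (2Z,4R,6E,9R)-1,1-bis(benzyloxy)-3,7,11-trimethyldodeca-2,6,10-triene-4,9-diyl diacetate, via alkenyllithium 13 (not isolated), via alkenyl(ethyl)zinc 14 (not isolated), via bis(ethylzinc) dialkoxide 15 (not isolated)
Conditions: 12 (1.6 equiv), t-BuLi (2 equiv per 12), Et2O, −78 °C; EtZnCl, → 0 °C; N,N,N′,N′-tetraethylethylenediamine; (−)-MIB (10 mol%), then 7 (pre-mixed with Et2Zn, 1 equiv), toluene, −10 °C; Ac2O, DMAP, rt
Reagents that add atoms: acetic anhydride CC(=O)OC(C)=O
Why: Iodine–lithium exchange and transmetalation keep the olefin geometry, and amino-alcohol-catalysed alkenylzinc addition under (−)-MIB delivers the alkenyl group to the Si face of the aldehyde to give 4R, after which both zinc alkoxides are acetylated in the same flask.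

**Step 8**
Reactants: 16 (2Z,4R,6E,9R)-1,1-bis(benzyloxy)-3,7,11-trimethyldodeca-2,6,10-triene-4,9-diyl diacetate
Product: 18 (1S,4R,6S,7R,9R)-4,9-diacetoxybisabola-2,10-dien-1-ol, via mixed benzaldehyde acetal 17 (not isolated)
Conditions: TMSOTf (10 mol%), 2,6-di-tert-butyl-4-methylpyridine (15 mol%), CH2Cl2 (0.01 M), −78 → −40 °C; Et3N; then AcOH/THF/H2O, rt
Reagents that add atoms: none
Why: Proposed new method: TMSOTf ionises the dibenzyl acetal to an O-benzyl oxocarbenium ion whose C1 is attacked by the C6=C7 olefin through a chair (O-benzyl and C7 equatorial, hence C1–O trans to the side chain; the 4-acetoxy group pseudoaxial to avoid A(1,2) strain with the C3 methyl, hence the 1S,6S sense from 4R), and the nascent C7 cation is quenched on the same face by a 1,5-hydride shift from the benzylic CH2 through a trans-fused six-membered chair (suprafacial addition of C1 and H across the 6E olefin gives 7R), after which the PhCH=O+ ion is trapped by the liberated BnOSiMe3 (regenerating TMSOTf) and acetal 17 is hydrolysed; the closest known reaction types are the Lewis acid Prins/carbonyl-ene cyclisation of neral to isopiperitenol and internal-redox 1,5-hydride transfers from benzyl ethers to cations.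

**Step 9**
Reactants: 18 (1S,4R,6S,7R,9R)-4,9-diacetoxybisabola-2,10-dien-1-ol; 19 angelic acid [(Z)-2-methylbut-2-enoic acid]
Product: 21 (1S,4R,6S,7R,9R)-4,9-diacetoxy-1-angeloyloxybisabola-2,10-diene (CNP0417294.1), via mixed angelic anhydride 20 (not isolated)
Conditions: 19, 2,4,6-trichlorobenzoyl chloride, Et3N, toluene, rt; then 18, 75 °C (no DMAP)
Reagents that add atoms: none
Why: Yamaguchi esterification through the mixed anhydride acylates the hindered allylic alcohol at oxygen (C1 configuration untouched), and leaving out a nucleophilic catalyst avoids angelate-to-tiglate isomerisation.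

**Compound list**
1 | 3-methylbut-2-enal (prenal) | CC(C)=CC=O | starting material
2 | 4,4,5,5-tetramethyl-2-(propa-1,2-dien-1-yl)-1,3,2-dioxaborolane (allenylboronic acid pinacol ester) | C=C=CB1OC(C)(C)C(C)(C)O1 | starting material
3 | (R)-6-methylhept-5-en-1-yn-4-ol | C#CC[C@@H](O)C=C(C)C | intermediate
4 | [(1E,4R)-4-(dimethylalumanyloxy)-2,6-dimethylhepta-1,5-dien-1-yl]dimethylalumane | C[Al](C)/C=C(\C)C[C@@H](O[Al](C)C)C=C(C)C | intermediate
5 | lithium butyl[(1E,4R)-4-(dimethylalumanyloxy)-2,6-dimethylhepta-1,5-dien-1-yl]dimethylalanate | [Li+].CCCC[Al-](C)(C)/C=C(\C)C[C@@H](O[Al](C)C)C=C(C)C | intermediate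
6 | (3E,6R)-4,8-dimethylnona-3,7-diene-1,6-diol | OCC/C=C(\C)C[C@@H](O)C=C(C)C | intermediate
7 | (3E,6R)-6-hydroxy-4,8-dimethylnona-3,7-dienal | O=CC/C=C(\C)C[C@@H](O)C=C(C)C | intermediate
8 | but-2-yn-1-ol | CC#CCO | starting material
9 | sodium 2,2-bis(2-methoxyethoxy)-3-methyl-2,5-dihydro-1,2-oxaaluminol-2-uide | [Na+].CC1=CCO[Al-]1(OCCOC)OCCOC | intermediate
10 | (Z)-3-iodobut-2-en-1-ol | OC/C=C(/C)I | intermediate
11 | (Z)-3-iodobut-2-enal | O=C/C=C(/C)I | intermediate
12 | (Z)-1,1-bis(benzyloxy)-3-iodobut-2-ene | C/C(I)=C/C(OCc1ccccc1)OCc1ccccc1 | intermediate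
13 | [4,4-bis(benzyloxy)but-2-en-2-yl]lithium (Li cis to the acetal carbon) | [Li]/C(C)=C\C(OCc1ccccc1)OCc1ccccc1 | intermediate
14 | [4,4-bis(benzyloxy)but-2-en-2-yl](ethyl)zinc (Zn cis to the acetal carbon) | CC[Zn]/C(C)=C\C(OCc1ccccc1)OCc1ccccc1 | intermediate
15 | bis(ethylzinc) dialkoxide of (2Z,4R,6E,9R)-1,1-bis(benzyloxy)-3,7,11-trimethyldodeca-2,6,10-triene-4,9-diol | C(OCc1ccccc1)(OCc1ccccc1)/C=C(/C)[C@H](O[Zn]CC)C/C=C(\C)C[C@@H](O[Zn]CC)C=C(C)C | intermediate
16 | (2Z,4R,6E,9R)-1,1-bis(benzyloxy)-3,7,11-trimethyldodeca-2,6,10-triene-4,9-diyl diacetate | C(OCc1ccccc1)(OCc1ccccc1)/C=C(/C)[C@H](OC(C)=O)C/C=C(\C)C[C@@H](OC(C)=O)C=C(C)C | intermediate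
17 | (1S,4R,6S,7R,9R)-1-[(benzyloxy)(phenyl)methoxy]bisabola-2,10-diene-4,9-diyl diacetate (both epimers at the acetal carbon) | C(c1ccccc1)(OCc1ccccc1)O[C@@H]1C=C(C)[C@H](OC(C)=O)C[C@H]1[C@H](C)C[C@H](C=C(C)C)OC(C)=O | intermediate
18 | (1S,4R,6S,7R,9R)-4,9-diacetoxybisabola-2,10-dien-1-ol = (1R,4S,5S)-5-[(2R,4R)-4-acetoxy-6-methylhept-5-en-2-yl]-4-hydroxy-2-methylcyclohex-2-en-1-yl acetate | O[C@@H]1C=C(C)[C@H](OC(C)=O)C[C@H]1[C@H](C)C[C@H](C=C(C)C)OC(C)=O | intermediate
19 | angelic acid [(Z)-2-methylbut-2-enoic acid] | C/C=C(/C)C(=O)O | starting material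
20 | (Z)-2-methylbut-2-enoic 2,4,6-trichlorobenzoic anhydride | C/C=C(/C)C(=O)OC(=O)c1c(Cl)cc(Cl)cc1Cl | intermediate
21 | (1S,4R,6S,7R,9R)-4,9-diacetoxy-1-angeloyloxybisabola-2,10-diene (CNP0417294.1) | C/C=C(/C)C(=O)O[C@@H]1C=C(C)[C@H](OC(C)=O)C[C@H]1[C@H](C)C[C@H](C=C(C)C)OC(C)=O | target

**Step count**
Total steps: 9. Longest linear sequence: 6 (steps 1, 2, 3, 7, 8, 9; the branch 4, 5, 6, 7, 8, 9 is equally long).

**Steps most likely to fail and fallbacks**

Step 8 is the least certain. The ways it can go wrong: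
- the facial bias from the 4-acetoxy group may be modest;
- the C9 acetate can capture the C7 cation or ionise;
- proton loss from C7 competes with the hydride shift.

Fallback: from 16, hydrolyse the acetal (PPTS, aqueous acetone) to the free enal (2Z,4R,6E,9R)-3,7,11-trimethyl-1-oxododeca-2,6,10-triene-4,9-diyl diacetate F1. Close the ring by a conventional Me2AlCl-promoted carbonyl-ene reaction (CH2Cl2, −78 °C) to the homoallylic alcohol (1R,4R,6S,9R)-4,9-diacetoxybisabola-2,7(14),10-trien-1-ol F2. Then set C7 separately by hydroxyl-directed hydrogenation of the 1,1-disubstituted olefin ([Rh(nbd)(dppb)]BF4, H2, CH2Cl2), which comes back to the route at 18. The ring closure is then no longer coupled to the hydride transfer, at the cost of one step, an uncertain regiochemistry of proton loss and an unproven facial sense in the hydrogenation.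

Step 7 is next. The aldehyde is enolisable and carries a free hydroxyl, and the alkenylzinc can chelate through its acetal oxygens, which may erode the enantioselectivity.

Fallback: from 12 and 7, add alkenyllithium 13 (2.2 equiv, the first equivalent deprotonating the hydroxyl) directly at −78 °C without zinc or ligand. This gives the C4-epimeric diol (2Z,4RS,6E,9R)-1,1-bis(benzyloxy)-3,7,11-trimethyldodeca-2,6,10-triene-4,9-diol F3. Oxidise both allylic alcohols with Dess–Martin periodinane to (2Z,6E)-1,1-bis(benzyloxy)-3,7,11-trimethyldodeca-2,6,10-triene-4,9-dione F4. Reduce both ketones under reagent control with (S)-2-methyl-CBS-oxazaborolidine and BH3·SMe2 to (2Z,4R,6E,9R)-1,1-bis(benzyloxy)-3,7,11-trimethyldodeca-2,6,10-triene-4,9-diol F5 (the alkenyl group is the large substituent at both carbonyls). Acetylate (Ac2O, Et3N, DMAP) to come back at 16.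

Step 3 is third. The secondary allylic alcohol may be over-oxidised, and the β,γ-unsaturated hydroxy aldehyde may isomerise.

Fallback: from 3, silylate (TBSCl, imidazole) to (R)-tert-butyldimethyl[(6-methylhept-5-en-1-yn-4-yl)oxy]silane F6. Carboaluminate and homologate with oxirane as in step 2 to (3E,6R)-6-[(tert-butyldimethylsilyl)oxy]-4,8-dimethylnona-3,7-dien-1-ol F7. Oxidise with Dess–Martin periodinane/NaHCO3 to (3E,6R)-6-[(tert-butyldimethylsilyl)oxy]-4,8-dimethylnona-3,7-dienal F8, where no second hydroxyl competes. Unite F8 with 14 under the step 7 conditions with Ac2O quench to (2Z,4R,6E,9R)-1,1-bis(benzyloxy)-9-[(tert-butyldimethylsilyl)oxy]-3,7,11-trimethyldodeca-2,6,10-trien-4-yl acetate F9. Remove the silyl group (Bu4NF/AcOH, THF) to (2Z,4R,6E,9R)-1,1-bis(benzyloxy)-9-hydroxy-3,7,11-trimethyldodeca-2,6,10-trien-4-yl acetate F10, and acetylate to come back at 16.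

**Further compounds**
F1 | step 8 | (2Z,4R,6E,9R)-3,7,11-trimethyl-1-oxododeca-2,6,10-triene-4,9-diyl diacetate | O=C/C=C(/C)[C@H](OC(C)=O)C/C=C(\C)C[C@@H](OC(C)=O)C=C(C)C
F2 | step 8 | (1R,4R,6S,9R)-4,9-diacetoxybisabola-2,7(14),10-trien-1-ol | O[C@@H]1C=C(C)[C@H](OC(C)=O)C[C@H]1C(=C)C[C@H](C=C(C)C)OC(C)=O
F3 | step 7 | (2Z,4RS,6E,9R)-1,1-bis(benzyloxy)-3,7,11-trimethyldodeca-2,6,10-triene-4,9-diol | C(OCc1ccccc1)(OCc1ccccc1)/C=C(/C)C(O)C/C=C(\C)C[C@@H](O)C=C(C)C
F4 | step 7 | (2Z,6E)-1,1-bis(benzyloxy)-3,7,11-trimethyldodeca-2,6,10-triene-4,9-dione | C(OCc1ccccc1)(OCc1ccccc1)/C=C(/C)C(=O)C/C=C(\C)CC(=O)C=C(C)C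
F5 | step 7 | (2Z,4R,6E,9R)-1,1-bis(benzyloxy)-3,7,11-trimethyldodeca-2,6,10-triene-4,9-diol | C(OCc1ccccc1)(OCc1ccccc1)/C=C(/C)[C@H](O)C/C=C(\C)C[C@@H](O)C=C(C)C
F6 | step 3 | (R)-tert-butyldimethyl[(6-methylhept-5-en-1-yn-4-yl)oxy]silane | C#CC[C@@H](O[Si](C)(C)C(C)(C)C)C=C(C)C
F7 | step 3 | (3E,6R)-6-[(tert-butyldimethylsilyl)oxy]-4,8-dimethylnona-3,7-dien-1-ol | OCC/C=C(\C)C[C@@H](O[Si](C)(C)C(C)(C)C)C=C(C)C
F8 | step 3 | (3E,6R)-6-[(tert-butyldimethylsilyl)oxy]-4,8-dimethylnona-3,7-dienal | O=CC/C=C(\C)C[C@@H](O[Si](C)(C)C(C)(C)C)C=C(C)C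
F9 | step 3 | (2Z,4R,6E,9R)-1,1-bis(benzyloxy)-9-[(tert-butyldimethylsilyl)oxy]-3,7,11-trimethyldodeca-2,6,10-trien-4-yl acetate | C(OCc1ccccc1)(OCc1ccccc1)/C=C(/C)[C@H](OC(C)=O)C/C=C(\C)C[C@@H](O[Si](C)(C)C(C)(C)C)C=C(C)C
F10 | step 3 | (2Z,4R,6E,9R)-1,1-bis(benzyloxy)-9-hydroxy-3,7,11-trimethyldodeca-2,6,10-trien-4-yl acetate | C(OCc1ccccc1)(OCc1ccccc1)/C=C(/C)[C@H](OC(C)=O)C/C=C(\C)C[C@@H](O)C=C(C)C
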